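**Strategy**

Everything rests on cutting two acyl–carbon bonds of the bicyclo[3.3.1]nonane: C1–C9 (bridging ketone to the bridgehead beside the gem-dimethyl carbon C8) and C2–C3 (in the enolised trione bridge). The feature exploited is that C9 and C4 hang as a 1,3-dicarbonyl on quaternary C5: C9, C5, C4, C3 and the aroyl carbon are stored as a dearomatised 6-aryl-pyran-2,4-dione whose lactone carbonyl is C9. The precursor is this pyrandione bearing an open ester chain C6–C7–C8–C1–C2. One base treatment moves C9 onto the ester enolate C1 (ring B: C1, C9, C5–C8), which uncages the diketone enolate C3 that closes onto ester C2 (ring A: C1–C5, C9).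

Key step: step 10

Numbering and abbreviations: C1–C9 are the core atoms of the target (C1 and C5 bridgeheads, C2–C4 trione bridge, C6 CH2, C7 CH, C8 CMe2, C9 bridging ketone). Prenyl = 3-methylbut-2-en-1-yl; TBS = tert-butyldimethylsilyl.

Assumption: the catalyst antipode written in step 9 is taken to give the drawn configuration; the mirror-image ligand would be used if the sense of induction proves opposite. In step 6 the alkaloid ether is chosen from the pseudo-enantiomeric pair so that the drawn product is formed.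

**Route**

Step 1
Reactants: 1 1-(3,4-dihydroxyphenyl)ethan-1-one
Product: 2 tert-butyl({1-[3,4-bis(TBSO)phenyl]ethenyl}oxy)dimethylsilane
Conditions: TBSOTf (3.3 equiv), Et3N, CH2Cl2, 0 °C → rt
Reagents that add atoms: tert-butyldimethylsilyl trifluoromethanesulfonate, CC(C)(C)[Si](C)(C)OS(=O)(=O)C(F)(F)F
Why: Silylation of both phenols and soft enolisation of the aryl methyl ketone to its silyl enol ether should occur in one operation, giving the protected nucleophile for the pyrone annulation.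

Step 2
Reactants: 2 tert-butyl({1-[3,4-bis(TBSO)phenyl]ethenyl}oxy)dimethylsilane; 3 malonyl dichloride
Product: 5 6-[3,4-bis(TBSO)phenyl]-4-hydroxy-2H-pyran-2-one, via dioxopentanoyl chloride 4 (not isolated)
Conditions: Et2O, −78 °C → rt
Reagents that add atoms: none
Why: C-acylation of the silyl enol ether by one acid chloride followed by enol O-acylation (lactonisation) by the second is the standard malonyl dichloride annulation to 6-aryl-4-hydroxy-2-pyrones.

Step 3
Reactants: 6 dimethyl 3,3-dimethylpentanedioate; 7 1-bromo-3-methylbut-2-ene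
Product: 9 dimethyl 3,3-dimethyl-2,4-bis(3-methylbut-2-en-1-yl)pentanedioate (diastereomer mixture), via monoprenyl diester 8 (not isolated)
Conditions: LiN(i-Pr)2 (1.1 equiv), THF, −78 °C, then 7 (1.1 equiv), −78 → 0 °C; recooled to −78 °C, LiN(i-Pr)2 (1.1 equiv), then a second portion of 1-bromo-3-methylbut-2-ene (1.1 equiv), −78 → 0 °C
Reagents that add atoms: 1-bromo-3-methylbut-2-ene (second equivalent), CC(C)=CCBr
Why: Two successive ester enolate alkylations (SN2 on the allylic bromide) should take place at the two CH2 groups in turn, one equivalent of bromide being consumed in each, since the remaining CH2 of 8 is deprotonated faster than the new, more hindered methine; the diastereomer mixture is corrected in step 5.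

Step 4
Reactants: 9 dimethyl 3,3-dimethyl-2,4-bis(3-methylbut-2-en-1-yl)pentanedioate
Product: 10 3,3-dimethyl-2,4-bis(3-methylbut-2-en-1-yl)pentanedioic acid (diastereomer mixture)
Conditions: KOH, MeOH–H2O, reflux; then cold 1 M HCl
Reagents that add atoms: potassium hydroxide, [K+].[OH-]
Why: Saponification of the hindered diester should go under forcing alkaline conditions that leave the trisubstituted alkenes untouched.

Step 5
Reactants: 10 3,3-dimethyl-2,4-bis(3-methylbut-2-en-1-yl)pentanedioic acid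
Product: 11 (3R,5S)-4,4-dimethyl-3,5-bis(3-methylbut-2-en-1-yl)oxane-2,6-dione (cis, meso)
Conditions: Ac2O, NaOAc (cat.), 100 °C; crystallisation
Reagents that add atoms: none
Why: Cyclodehydration to the glutaric anhydride with enolisation-mediated epimerisation should converge on the more stable cis (diequatorial, meso) anhydride, which fixes the syn relation of the two prenyl-bearing carbons.

Step 6
Reactants: 11 (3R,5S)-4,4-dimethyl-3,5-bis(3-methylbut-2-en-1-yl)oxane-2,6-dione
Product: 12 (2S,4R)-5-methoxy-3,3-dimethyl-2,4-bis(3-methylbut-2-en-1-yl)-5-oxopentanoic acid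
Conditions: (DHQ)2AQN or (DHQD)2AQN (20 mol%, the one selected for the 2S,4R acid), MeOH (10 equiv), Et2O, −20 °C
Reagents that add atoms: methanol, CO
Why: Cinchona-alkaloid-catalysed asymmetric methanolysis (desymmetrisation of a meso anhydride) should open the carbonyl beside the (R)-carbon, so the carbon that keeps the free acid (the later C7) is S and the absolute configuration of the route is set here.

Step 7
Reactants: 12 (2S,4R)-5-methoxy-3,3-dimethyl-2,4-bis(3-methylbut-2-en-1-yl)-5-oxopentanoic acid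
Product: 14 methyl (2R,4S)-4-formyl-3,3,7-trimethyl-2-(3-methylbut-2-en-1-yl)oct-6-enoate, via acid chloride 13 (not isolated)
Conditions: 1-chloro-N,N,2-trimethylprop-1-en-1-amine, CH2Cl2, 0 °C; then LiAlH(O-t-Bu)3, THF, −78 °C
Reagents that add atoms: none
Why: Neutral acid chloride formation followed by hydride reduction with the mild, bulky LiAlH(O-t-Bu)3 should stop at the aldehyde and spare the methyl ester, and the α-stereocentre (C7) beside the quaternary carbon should not epimerise at −78 °C.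

Step 8
Reactants: 5 6-[3,4-bis(TBSO)phenyl]-4-hydroxy-2H-pyran-2-one; 14 methyl (2R,4S)-4-formyl-3,3,7-trimethyl-2-(3-methylbut-2-en-1-yl)oct-6-enoate
Product: 16 methyl (2R,4R)-4-({6-[3,4-bis(TBSO)phenyl]-4-hydroxy-2-oxo-2H-pyran-3-yl}methyl)-3,3,7-trimethyl-2-(3-methylbut-2-en-1-yl)oct-6-enoate, via alkylidene pyrandione 15 (not isolated)
Conditions: diethyl 2,6-dimethyl-1,4-dihydropyridine-3,5-dicarboxylate (1.2 equiv), L-proline (20 mol%), CH2Cl2, rt
Reagents that add atoms: none
Why: Three-component reductive alkylation (Knoevenagel condensation at C3 of the pyrone, then hydride transfer from the dihydropyridine to the 1-oxadiene) should forge C5–C6; C7 is expected to hold because its enamine would be tetrasubstituted and flanked by the quaternary carbon, and hydride transfer at rt should outrun cycloaddition of 15.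

Step 9
Reactants: 16 methyl (2R,4R)-4-({6-[3,4-bis(TBSO)phenyl]-4-hydroxy-2-oxo-2H-pyran-3-yl}methyl)-3,3,7-trimethyl-2-(3-methylbut-2-en-1-yl)oct-6-enoate; 17 3-methylbut-2-en-1-yl acetate
Product: 18 methyl (2R,4R)-4-({(3S)-6-[3,4-bis(TBSO)phenyl]-3-(3-methylbut-2-en-1-yl)-2,4-dioxo-3,4-dihydro-2H-pyran-3-yl}methyl)-3,3,7-trimethyl-2-(3-methylbut-2-en-1-yl)oct-6-enoate
Conditions: Pd2(dba)3·CHCl3 (2.5 mol%, zerovalent palladium), (R,R)-DACH-phenyl bis(diphenylphosphinobenzamide) ligand (7.5 mol%), Et3N, CH2Cl2, rt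
Reagents that add atoms: none
Why: Dearomatising Tsuji–Trost C-allylation of the pyronate by the π-prenyl palladium complex should give the linear prenyl group at the less hindered allyl terminus, any O-prenyl ether re-ionising to the C-alkylated dione; the chiral pocket of the ligand selects the pyronate face and so sets quaternary C5 as S.

Step 10
Reactants: 18 methyl (2R,4R)-4-({(3S)-6-[3,4-bis(TBSO)phenyl]-3-(3-methylbut-2-en-1-yl)-2,4-dioxo-3,4-dihydro-2H-pyran-3-yl}methyl)-3,3,7-trimethyl-2-(3-methylbut-2-en-1-yl)oct-6-enoate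
Product: 20 (1S,5S,7R)-3-[3,4-bis(TBSO)benzoyl]-4-hydroxy-8,8-dimethyl-1,5,7-tris(3-methylbut-2-en-1-yl)bicyclo[3.3.1]non-3-ene-2,9-dione, via cyclohexanone diketone 19 (not isolated)
Conditions: LiN(i-Pr)2 (1.3 equiv), THF–DMPU (5:1), −78 °C → rt, then 45 °C; 1 M HCl work-up
Reagents that add atoms: none
Why: LiN(i-Pr)2 can only deprotonate C1–H (the pyran-2,4-dione has no acidic C–H), and the ester enolate adds to the enol-lactone carbonyl C9, whose tetrahedral intermediate collapses with C9–O cleavage to give cyclohexanone 19 as the lithium enolate of its aryl 1,3-diketone; the central carbon C3 of that enolate then attacks the C2 methyl ester, held 1,3-diaxial to the C5 acyl arm, and loss of methoxide gives the enolised trione as the thermodynamic sink. The closest known reaction types are the Dieckmann condensation with a lactone or enol ester as acyl donor and the Claisen cyclisation of a 1,3-diketone onto an ester that builds acylphloroglucinols. Ring B (C1, C9, C5, C6, C7, C8) closes by 6-exo-trig acyl substitution at C9 and ring A (C1, C2, C3, C4, C5, C9) by 6-exo-trig acyl substitution at C2. The only new stereocentre, C1, is set in the first closure by a chair transition state in which the C5 and C7 prenyl groups are equatorial, the pyranone carbonyl C4 on C5 is axial, and the planar enolate carbon C2 takes the axial site anti to the developing C9 alkoxide (open, non-chelated arrangement favoured by DMPU) while the C1 prenyl group goes equatorial; C5 and C7 are carried unchanged from 18. The step needs attack at C9 rather than at the vinylogous-ester carbonyl C4, secured because only addition to the enol lactone becomes irreversible by expelling a stabilised enolate, and C- over O-acylation in the second closure, secured because an O-acyl enol lactone stays an acyl donor towards methoxide whereas the C-acylated trione is deprotonated and leaves the equilibrium.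

Step 11
Reactants: 20 (1S,5S,7R)-3-[3,4-bis(TBSO)benzoyl]-4-hydroxy-8,8-dimethyl-1,5,7-tris(3-methylbut-2-en-1-yl)bicyclo[3.3.1]non-3-ene-2,9-dione
Product: 21 aristophenone A, (1S,5S,7R)-3-(3,4-dihydroxybenzoyl)-4-hydroxy-8,8-dimethyl-1,5,7-tris(3-methylbut-2-en-1-yl)bicyclo[3.3.1]non-3-ene-2,9-dione
Conditions: Bu4NF, AcOH, THF, 0 °C
Reagents that add atoms: none
Why: Buffered fluoride desilylation of the two aryl silyl ethers should free the catechol without acid (no prenyl–enol cyclisation) and without strong base (no retro-Claisen or catechol oxidation).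

**Compound list**

1 | 1-(3,4-dihydroxyphenyl)ethan-1-one | CC(=O)c1ccc(O)c(O)c1 | starting material
2 | tert-butyl({1-[3,4-bis(TBSO)phenyl]ethenyl}oxy)dimethylsilane | C=C(O[Si](C)(C)C(C)(C)C)c1ccc(O[Si](C)(C)C(C)(C)C)c(O[Si](C)(C)C(C)(C)C)c1 | intermediate
3 | malonyl dichloride | O=C(Cl)CC(=O)Cl | starting material
4 | 5-[3,4-bis(TBSO)phenyl]-3,5-dioxopentanoyl chloride (not isolated) | O=C(Cl)CC(=O)CC(=O)c1ccc(O[Si](C)(C)C(C)(C)C)c(O[Si](C)(C)C(C)(C)C)c1 | intermediate
5 | 6-[3,4-bis(TBSO)phenyl]-4-hydroxy-2H-pyran-2-one | O=C1C=C(O)C=C(c2ccc(O[Si](C)(C)C(C)(C)C)c(O[Si](C)(C)C(C)(C)C)c2)O1 | intermediate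
6 | dimethyl 3,3-dimethylpentanedioate | COC(=O)CC(C)(C)CC(=O)OC | starting material
7 | 1-bromo-3-methylbut-2-ene (prenyl bromide) | CC(C)=CCBr | starting material
8 | dimethyl 3,3-dimethyl-2-(3-methylbut-2-en-1-yl)pentanedioate (racemic, not isolated) | COC(=O)CC(C)(C)C(CC=C(C)C)C(=O)OC | intermediate
9 | dimethyl 3,3-dimethyl-2,4-bis(3-methylbut-2-en-1-yl)pentanedioate (diastereomer mixture) | COC(=O)C(CC=C(C)C)C(C)(C)C(CC=C(C)C)C(=O)OC | intermediate
10 | 3,3-dimethyl-2,4-bis(3-methylbut-2-en-1-yl)pentanedioic acid (diastereomer mixture) | OC(=O)C(CC=C(C)C)C(C)(C)C(CC=C(C)C)C(=O)O | intermediate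
11 | (3R,5S)-4,4-dimethyl-3,5-bis(3-methylbut-2-en-1-yl)oxane-2,6-dione (cis, meso) | O=C1[C@@H](CC=C(C)C)C(C)(C)[C@@H](CC=C(C)C)C(=O)O1 | intermediate
12 | (2S,4R)-5-methoxy-3,3-dimethyl-2,4-bis(3-methylbut-2-en-1-yl)-5-oxopentanoic acid | OC(=O)[C@@H](CC=C(C)C)C(C)(C)[C@@H](CC=C(C)C)C(=O)OC | intermediate
13 | methyl (2R,4S)-4-(chlorocarbonyl)-3,3,7-trimethyl-2-(3-methylbut-2-en-1-yl)oct-6-enoate (not isolated) | ClC(=O)[C@@H](CC=C(C)C)C(C)(C)[C@@H](CC=C(C)C)C(=O)OC | intermediate
14 | methyl (2R,4S)-4-formyl-3,3,7-trimethyl-2-(3-methylbut-2-en-1-yl)oct-6-enoate | O=C[C@@H](CC=C(C)C)C(C)(C)[C@@H](CC=C(C)C)C(=O)OC | intermediate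
15 | methyl (2R,4R)-4-({6-[3,4-bis(TBSO)phenyl]-2,4-dioxo-2H-pyran-3(4H)-ylidene}methyl)-3,3,7-trimethyl-2-(3-methylbut-2-en-1-yl)oct-6-enoate (alkene geometry open, not isolated) | CC(C)=CC[C@H](C=C1C(=O)C=C(c2ccc(O[Si](C)(C)C(C)(C)C)c(O[Si](C)(C)C(C)(C)C)c2)OC1=O)C(C)(C)[C@@H](CC=C(C)C)C(=O)OC | intermediate
16 | methyl (2R,4R)-4-({6-[3,4-bis(TBSO)phenyl]-4-hydroxy-2-oxo-2H-pyran-3-yl}methyl)-3,3,7-trimethyl-2-(3-methylbut-2-en-1-yl)oct-6-enoate | CC(C)=CC[C@H](CC1=C(O)C=C(c2ccc(O[Si](C)(C)C(C)(C)C)c(O[Si](C)(C)C(C)(C)C)c2)OC1=O)C(C)(C)[C@@H](CC=C(C)C)C(=O)OC | intermediate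
17 | 3-methylbut-2-en-1-yl acetate (prenyl acetate) | CC(=O)OCC=C(C)C | starting material
18 | methyl (2R,4R)-4-({(3S)-6-[3,4-bis(TBSO)phenyl]-3-(3-methylbut-2-en-1-yl)-2,4-dioxo-3,4-dihydro-2H-pyran-3-yl}methyl)-3,3,7-trimethyl-2-(3-methylbut-2-en-1-yl)oct-6-enoate | CC(C)=CC[C@H](C[C@]1(CC=C(C)C)C(=O)OC(c2ccc(O[Si](C)(C)C(C)(C)C)c(O[Si](C)(C)C(C)(C)C)c2)=CC1=O)C(C)(C)[C@@H](CC=C(C)C)C(=O)OC | intermediate
19 | methyl (1S,3S,5R)-3-{3-[3,4-bis(TBSO)phenyl]-3-oxopropanoyl}-6,6-dimethyl-1,3,5-tris(3-methylbut-2-en-1-yl)-2-oxocyclohexane-1-carboxylate (formed as its enolate, not isolated) | CC(C)=CC[C@@H]1C[C@@](CC=C(C)C)(C(=O)CC(=O)c2ccc(O[Si](C)(C)C(C)(C)C)c(O[Si](C)(C)C(C)(C)C)c2)C(=O)[C@@](CC=C(C)C)(C(=O)OC)C1(C)C | intermediate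
20 | (1S,5S,7R)-3-[3,4-bis(TBSO)benzoyl]-4-hydroxy-8,8-dimethyl-1,5,7-tris(3-methylbut-2-en-1-yl)bicyclo[3.3.1]non-3-ene-2,9-dione | CC(C)=CC[C@@H]1C[C@]2(CC=C(C)C)C(=O)[C@@](CC=C(C)C)(C(=O)C(C(=O)c3ccc(O[Si](C)(C)C(C)(C)C)c(O[Si](C)(C)C(C)(C)C)c3)=C2O)C1(C)C | intermediate
21 | aristophenone A, (1S,5S,7R)-3-(3,4-dihydroxybenzoyl)-4-hydroxy-8,8-dimethyl-1,5,7-tris(3-methylbut-2-en-1-yl)bicyclo[3.3.1]non-3-ene-2,9-dione | CC(C)=CC[C@@H]1C[C@]2(CC=C(C)C)C(=O)[C@@](CC=C(C)C)(C(=O)C(C(=O)c3ccc(O)c(O)c3)=C2O)C1(C)C | target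

**Step count and risks**

Total step count: 11. Longest linear sequence: 9 steps (steps 3–11, from dimethyl 3,3-dimethylpentanedioate); the pyrone branch (steps 1–2) joins at step 8.

Steps most likely to fail:

1. Step 10 (key step). The first closure may place the C1 ester equatorial (a lithium-chelated transition state), so the diketone enolate cannot reach it, or the cascade may stall after acyl transfer because the lithium diketonate acylates the hindered ester too slowly. The fallback sets out from 18 and comes back at 20. The enol lactone of 18 would be opened at C9 with NaOMe in MeOH at 0 °C to dimethyl (2S,4R,6R)-2-{3-[3,4-bis(TBSO)phenyl]-3-oxopropanoyl}-5,5-dimethyl-2,4,6-tris(3-methylbut-2-en-1-yl)heptanedioate F1. F1 would then be heated with excess NaOMe in MeOH–THF, so that the Dieckmann closure C1–C9 is reversible, C1 epimers that cannot bridge revert, and only the cis-diaxial cyclohexanone is drained by the Claisen closure C2–C3 to the trione enolate of 20.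

2. Step 9. The chiral palladium complex may discriminate the two pyronate faces poorly (C5 epimers), and O-prenylation or attack at the tertiary allyl terminus may compete. The fallback sets out from 16 and comes back at 20. 16 would be prenylated with 17 and Pd(PPh3)4 (zerovalent palladium) without stereocontrol, giving 18 together with its C5 epimer, methyl (2R,4R)-4-({(3R)-6-[3,4-bis(TBSO)phenyl]-3-(3-methylbut-2-en-1-yl)-2,4-dioxo-3,4-dihydro-2H-pyran-3-yl}methyl)-3,3,7-trimethyl-2-(3-methylbut-2-en-1-yl)oct-6-enoate F2. The mixture would be taken through the step 10 conditions, where F2 should give the 7-endo diastereomer (1R,5R,7R)-3-[3,4-bis(TBSO)benzoyl]-4-hydroxy-8,8-dimethyl-1,5,7-tris(3-methylbut-2-en-1-yl)bicyclo[3.3.1]non-3-ene-2,9-dione F3. Separation is deferred to the rigid bicycles, where 20 and F3 differ in ring conformation, and 20 continues to step 11.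

3. Step 8. Knoevenagel condensation of the neopentyl-type aldehyde may be slow, C7 may epimerise through the proline enamine, or the 1-oxadiene 15 may be captured by the C1 prenyl alkene in an intramolecular hetero-Diels–Alder reaction before hydride transfer. The fallback sets out from 14 (with 2) and comes back at 16. 14 would be condensed with dimethyl malonate (TiCl4, pyridine, THF, 0 °C; no amine, and a much less reactive heterodiene) to dimethyl 2-[(2R,4R)-5-methoxy-3,3-dimethyl-2,4-bis(3-methylbut-2-en-1-yl)-5-oxopentylidene]propanedioate F4. Conjugate reduction with NaBH4 (MeOH, 0 °C) would give dimethyl 2-[(2R,4R)-5-methoxy-3,3-dimethyl-2,4-bis(3-methylbut-2-en-1-yl)-5-oxopentyl]propanedioate F5. LiOH (THF–H2O, rt) would hydrolyse only the unhindered malonate esters to 2-[(2R,4R)-5-methoxy-3,3-dimethyl-2,4-bis(3-methylbut-2-en-1-yl)-5-oxopentyl]propanedioic acid F6. 1-Chloro-N,N,2-trimethylprop-1-en-1-amine would convert F6 into methyl (2R,4R)-4-[3-chloro-2-(chlorocarbonyl)-3-oxopropyl]-3,3,7-trimethyl-2-(3-methylbut-2-en-1-yl)oct-6-enoate F7, which would be annulated with silyl enol ether 2 as in step 2 to give 16.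

**Further compounds**

F1 | step 10 | dimethyl (2S,4R,6R)-2-{3-[3,4-bis(TBSO)phenyl]-3-oxopropanoyl}-5,5-dimethyl-2,4,6-tris(3-methylbut-2-en-1-yl)heptanedioate | CC(C)=CC[C@H](C[C@](CC=C(C)C)(C(=O)OC)C(=O)CC(=O)c1ccc(O[Si](C)(C)C(C)(C)C)c(O[Si](C)(C)C(C)(C)C)c1)C(C)(C)[C@@H](CC=C(C)C)C(=O)OC
F2 | step 9 | methyl (2R,4R)-4-({(3R)-6-[3,4-bis(TBSO)phenyl]-3-(3-methylbut-2-en-1-yl)-2,4-dioxo-3,4-dihydro-2H-pyran-3-yl}methyl)-3,3,7-trimethyl-2-(3-methylbut-2-en-1-yl)oct-6-enoate | CC(C)=CC[C@H](C[C@@]1(CC=C(C)C)C(=O)OC(c2ccc(O[Si](C)(C)C(C)(C)C)c(O[Si](C)(C)C(C)(C)C)c2)=CC1=O)C(C)(C)[C@@H](CC=C(C)C)C(=O)OC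
F3 | step 9 | (1R,5R,7R)-3-[3,4-bis(TBSO)benzoyl]-4-hydroxy-8,8-dimethyl-1,5,7-tris(3-methylbut-2-en-1-yl)bicyclo[3.3.1]non-3-ene-2,9-dione | CC(C)=CC[C@@H]1C[C@@]2(CC=C(C)C)C(=O)[C@](CC=C(C)C)(C(=O)C(C(=O)c3ccc(O[Si](C)(C)C(C)(C)C)c(O[Si](C)(C)C(C)(C)C)c3)=C2O)C1(C)C
F4 | step 8 | dimethyl 2-[(2R,4R)-5-methoxy-3,3-dimethyl-2,4-bis(3-methylbut-2-en-1-yl)-5-oxopentylidene]propanedioate | COC(=O)C(=C[C@@H](CC=C(C)C)C(C)(C)[C@@H](CC=C(C)C)C(=O)OC)C(=O)OC
F5 | step 8 | dimethyl 2-[(2R,4R)-5-methoxy-3,3-dimethyl-2,4-bis(3-methylbut-2-en-1-yl)-5-oxopentyl]propanedioate | COC(=O)C(C[C@@H](CC=C(C)C)C(C)(C)[C@@H](CC=C(C)C)C(=O)OC)C(=O)OC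
F6 | step 8 | 2-[(2R,4R)-5-methoxy-3,3-dimethyl-2,4-bis(3-methylbut-2-en-1-yl)-5-oxopentyl]propanedioic acid | OC(=O)C(C[C@@H](CC=C(C)C)C(C)(C)[C@@H](CC=C(C)C)C(=O)OC)C(=O)O
F7 | step 8 | methyl (2R,4R)-4-[3-chloro-2-(chlorocarbonyl)-3-oxopropyl]-3,3,7-trimethyl-2-(3-methylbut-2-en-1-yl)oct-6-enoate | ClC(=O)C(C[C@@H](CC=C(C)C)C(C)(C)[C@@H](CC=C(C)C)C(=O)OC)C(=O)Cl
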